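## The problem

Compound 20, [(1S,2S,5S,6S)-2,5-bis(benzoyloxy)-1,6-dihydroxycyclohex-3-en-1-yl]methyl benzoate, is a single cyclohexene ring numbered here C1 (the carbinol carbon that carries the C7H2OBz arm), C2 (CHOBz), C3=C4, C5 (CHOBz) and C6 (CHOH). Four contiguous stereocentres, C5–C6–C1–C2, fill the saturated half of the ring, with C1–OH, C6–OH and C5–OBz on one face and C2–OBz and C7 on the other; C1 is fully substituted and cannot be corrected once the ring exists. C5 and C6 form a cis-diol pattern that a sugar can supply, but they can dictate C1 and C2 only if their information is relayed through the ring-forming event. Five oxygens must be told apart: three are benzoylated (primary C7, allylic C2 and C5) and two stay free (tertiary C1, secondary C6), and C5–O and C6–O are cis neighbours between which an acyl group can migrate. The two allylic benzoates flank the alkene and invite ionisation, allylic transposition or elimination toward an arene, so every strongly basic, reducing or hot step has to come before benzoylation. The feature that opens the problem is that C7–C1(O)–C6(O)–C5(O)–C4 has the oxygen pattern and configuration of C1–C5 of D-galactonic acid, while C4=C3–C2(O) is an allyl unit whose inner terminus C4 is the carbon that carries the ring oxygen of a galactono-1,5-lactone. C1–C2 is then the bond made, and O–C4 the bond lost, in a [3,3] shift of that lactone's ketene acetal.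

## Retrosynthesis

Sugar intermediates keep carbohydrate numbering with the prefix gal-: gal-C1 becomes C7, gal-C2 C1, gal-C3 C6, gal-C4 C5, gal-C5 C4, gal-C6 C3, and the added carbon gal-C7 becomes C2.

**C5 benzoate.** The last bond cut is the acyl–O bond at C5, leading from 20 to triol 19 and benzoyl chloride 17. The C5 hydroxyl is allylic and flanked by an sp2 carbon, whereas the C6 hydroxyl sits next to the fully substituted C1 and the C1 hydroxyl is tertiary, so a kinetic monoacylation should pick C5. The neighbouring option, separate protecting groups on gal-O3 and gal-O4 from the start, would sacrifice the 3,4-acetonide, which is needed earlier for one-step protection, for tying back the β-oxygen and for pre-forming the boat. The forward reaction must run cold and without nucleophilic catalyst so that no benzoyl migration follows.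

**C7 and C2 benzoates, protecting groups, oxidation level.** Triol 19 comes from dibenzoate 18 by acid hydrolysis of the MOM ether and the acetonide. Dibenzoate 18 comes from diol 16 and two equivalents of 17, diol 16 from PMB ether 15 by oxidative debenzylation, and 15 from carboxylic acid 14 by hydride reduction. The order is fixed by the sensitivity of the benzoates: the hydride step and all base chemistry lie before the first acylation. None of these cuts changes the skeleton; they reduce the problem to acid 14, which carries all four stereocentres.

**C1–C2 (key disconnection).** Acid 14 is cut at C1–C2 with reconnection of C4 to the carboxyl oxygen, which gives the 1,5-lactone 11 by way of its silyl ketene acetal 12. A C2–C3 cut (carbonyl addition) would leave C2 to substrate bias beside a quaternary centre, and a C3=C4 cut (metathesis) would require C1 and C2 to be built beforehand on an open chain. The sigmatropic cut sets C1 and C2 together from information already in the substrate and returns the skeleton to a hexonolactone plus one carbon. The forward reaction demands enolisation at gal-C2 without loss of the β-oxygen at gal-C3, a boat transition state, which the lactone ring imposes, and a geometrically pure (E)-enol ether, because the alkene geometry becomes the configuration of C2.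

**Enol ether.** Lactone 11 is cut at the vinyl C–O bond to alkenyl boronate 9 and 4-methoxybenzyl alcohol 10, and 9 at gal-C6=gal-C7 to aldehyde 8. A one-step alkoxymethylene Wittig reaction would be shorter, but it gives both alkene isomers and only the (E)-isomer leads to 20. A CrCl2-mediated boron olefination gives the (E)-alkene, and a Cu(OAc)2-promoted C–O coupling retains it. Neither uses strong base, which the α-acyloxy aldehyde and the lactone would not tolerate.

**Oxidation states at gal-C1 and gal-C6.** Aldehyde 8 comes from alcohol 7, which comes from silyl ether 6. Lactone 6 comes from lactol 5, and 5 from thioglycoside 4. The lactone is made before the alkene because unmasking the anomeric carbon needs an electrophilic bromine source that an enol ether would not survive.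

**Protecting groups on the sugar.** Thioglycoside 4 is reduced through MOM ether formation (from 3), primary silylation (from 2) and acetonation of the cis-3,4-diol (from 1). Phenyl 1-thio-β-D-galactopyranoside 1 already holds C5, C6, C7 and the relay centre gal-C5 in the correct absolute sense. The configuration at gal-C2 is erased at the ketene acetal and set anew as C1.

## Roads not taken

Alternative 1: The ring is cut at C1–C2 and C5–C6, which leads back to furan A1 and 2-bromoacrolein A2. A chiral oxazaborolidinone Lewis acid would join A1 and A2 in an enantioselective Diels–Alder reaction to the oxanorbornene aldehyde A3. The merit is that one catalytic step from bulk chemicals makes the carbocycle, the quaternary carbon and C7; in step count to the ring this road is clearly better than the chosen one, which needs ten steps. Its weak points lie after the cycloaddition. A3 holds few of the target's features: C2 and C5 share one bridging oxygen and are therefore cis, while 20 needs them trans, so the bridge opening must bring in one benzoate with inversion. C6 is a methylene that must be oxygenated cis to C5–O, and bromide at C1 must be exchanged for hydroxyl with defined configuration. Adducts of A1 also revert readily, and the later sequence is a chain of substrate-controlled operations on a strained, elimination-prone bicycle. The chosen plan is longer to the ring, but at ring closure it already has all five oxygens at the correct oxidation level and all four stereocentres.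

Alternative 2: The ring is cut at C2–C3. A branched chain derived from L-ribose A4 would be elaborated to the aldehyde–(Z)-vinyl iodide A5, and CrCl2 with catalytic NiCl2 would close A5 by Nozaki–Hiyama–Kishi addition to cyclohexenol A6. The endgame is better than the chosen one: A6 already carries the C5 and C7 benzoates and a C1,C6-acetonide, so benzoylation of C2–OH and acetal hydrolysis finish the synthesis with no regioselective acylation. The weak point is C2, which is created in the carbonyl addition itself on an aldehyde attached to the quaternary C1. Nothing but the conformation of the tethered chain decides the face, and correction by inversion at a neopentyl allylic carbinol is unattractive. The quaternary centre also has to be built on A4 by a separate branching step with its own stereochemical question, and the (Z)-vinyl iodide of A5 needs a further selective olefination. The chosen plan pays with a five-step endgame that includes a regioselective benzoylation; against this it derives both new centres from elements that cannot vary, the face of the vinyl arm and the alkene geometry.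

Alternative 3: Both the C6–O bond and the C1–O acetal bond are cut, which leads to the achiral para-quinol benzoate A7 and cyclohexanecarbaldehyde A8. A chiral BINOL-derived phosphoric acid would tie the C1 hydroxyl of A7 to the carbonyl carbon of A8 and guide the oxa-Michael addition to one enone arm, giving the cis-fused dioxolane enone A9. The merits are catalytic absolute control, an aromatic starting material, and C1 and C6 set with the correct cis relation in very few steps; this is again shorter to a chiral ring than the chosen plan. The weak point is the oxidation pattern of A9, which has the alkene at C2=C3, a ketone at C4 and a methylene at C5. The target needs oxygen at C2 and C5 and the alkene at C3=C4, so an α-oxygenation, an epoxidation and a reductive transposition must follow, and the cis-fused acetal would steer the C5 oxygen to the face opposite C6–O, the wrong one. This road moves the difficulty from ring formation to stereocontrolled redox adjustment, which the chosen plan avoids because the sugar already carries every oxygen.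

Key step: step 10

Assumption: phenyl 1-thio-β-D-galactopyranoside 1 is taken as the purchasable, crystalline form of D-galactose.

## Steps

Step 1
Reactants: 1 phenyl 1-thio-β-D-galactopyranoside
Product: 2 phenyl 3,4-O-isopropylidene-1-thio-β-D-galactopyranoside
Conditions: Me2C(OMe)2, CSA (cat.), acetone, rt; Et3N quench
Reagents that add atoms: 2,2-dimethoxypropane, COC(C)(C)OC
Why: Acid-catalysed transketalisation under thermodynamic control; the cis-3,4-diol closes the five-membered dioxolane and leaves the 2- and 6-hydroxyls free. No stereocentre is touched.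

Step 2
Reactants: 2 phenyl 3,4-O-isopropylidene-1-thio-β-D-galactopyranoside
Product: 3 phenyl 6-O-(tert-butyldimethylsilyl)-3,4-O-isopropylidene-1-thio-β-D-galactopyranoside
Conditions: TBSCl, imidazole, DMF, 0 °C
Reagents that add atoms: tert-butyldimethylsilyl chloride, CC(C)(C)[Si](C)(C)Cl
Why: Selective silylation of the primary hydroxyl; the secondary 2-hydroxyl beside the anomeric centre reacts far more slowly.

Step 3
Reactants: 3 phenyl 6-O-(tert-butyldimethylsilyl)-3,4-O-isopropylidene-1-thio-β-D-galactopyranoside
Product: 4 phenyl 6-O-(tert-butyldimethylsilyl)-3,4-O-isopropylidene-2-O-(methoxymethyl)-1-thio-β-D-galactopyranoside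
Conditions: MOMCl, iPr2NEt, Bu4NI (cat.), CH2Cl2, 40 °C
Reagents that add atoms: chloromethyl methyl ether, COCCl
Why: O-alkylation of the remaining hydroxyl as a base-stable acetal ether. MOM is small, stable to amide base and leaves in the same acid step as the acetonide.

Step 4
Reactants: 4 phenyl 6-O-(tert-butyldimethylsilyl)-3,4-O-isopropylidene-2-O-(methoxymethyl)-1-thio-β-D-galactopyranoside
Product: 5 6-O-(tert-butyldimethylsilyl)-3,4-O-isopropylidene-2-O-(methoxymethyl)-D-galactopyranose (anomeric mixture)
Conditions: NBS, NaHCO3, acetone/H2O 9:1, −15 °C
Reagents that add atoms: water, O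
Why: Thioglycoside hydrolysis; bromination at sulfur gives the oxocarbenium ion, which water captures. Bicarbonate keeps the silyl ether and acetals intact.

Step 5
Reactants: 5 6-O-(tert-butyldimethylsilyl)-3,4-O-isopropylidene-2-O-(methoxymethyl)-D-galactopyranose (anomeric mixture)
Product: 6 6-O-(tert-butyldimethylsilyl)-3,4-O-isopropylidene-2-O-(methoxymethyl)-D-galactono-1,5-lactone
Conditions: Dess–Martin periodinane, NaHCO3, CH2Cl2, rt
Reagents that add atoms: none
Why: Lactol-to-lactone oxidation with a neutral hypervalent iodine oxidant; both anomers converge and no other hydroxyl is free.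

Step 6
Reactants: 6 6-O-(tert-butyldimethylsilyl)-3,4-O-isopropylidene-2-O-(methoxymethyl)-D-galactono-1,5-lactone
Product: 7 3,4-O-isopropylidene-2-O-(methoxymethyl)-D-galactono-1,5-lactone
Conditions: HF·pyridine, pyridine, THF, 0 °C → rt
Reagents that add atoms: none
Why: Fluoride-mediated desilylation under buffered, non-basic conditions that do not open or enolise the lactone.

Step 7
Reactants: 7 3,4-O-isopropylidene-2-O-(methoxymethyl)-D-galactono-1,5-lactone
Product: 8 3,4-O-isopropylidene-2-O-(methoxymethyl)-D-galacto-hexodialdono-1,5-lactone (gal-C6 aldehyde of 7)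
Conditions: Dess–Martin periodinane, NaHCO3, CH2Cl2, 0 °C → rt
Reagents that add atoms: none
Why: Dess–Martin oxidation of the primary alcohol without base, so the α-acyloxy aldehyde keeps its gal-C5 configuration. The aldehyde should be used crude in step 8.

Step 8
Reactants: 8 3,4-O-isopropylidene-2-O-(methoxymethyl)-D-galacto-hexodialdono-1,5-lactone (gal-C6 aldehyde of 7)
Product: 9 (E)-6,7-dideoxy-3,4-O-isopropylidene-2-O-(methoxymethyl)-7-(4,4,5,5-tetramethyl-1,3,2-dioxaborolan-2-yl)-D-galacto-hept-6-enono-1,5-lactone
Conditions: Cl2CHBpin, CrCl2, LiI, THF, rt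
Reagents that add atoms: 2-(dichloromethyl)-4,4,5,5-tetramethyl-1,3,2-dioxaborolane, ClC(Cl)B1OC(C)(C)C(C)(C)O1
Why: Takai–Utimoto boron olefination; a geminal dichromium carbenoid generated by divalent chromium adds to the aldehyde and eliminates to the (E)-alkenylboronate. The reagent is non-basic and leaves the lactone and the gal-C5 centre alone.

Step 9
Reactants: 9 (E)-6,7-dideoxy-3,4-O-isopropylidene-2-O-(methoxymethyl)-7-(4,4,5,5-tetramethyl-1,3,2-dioxaborolan-2-yl)-D-galacto-hept-6-enono-1,5-lactone; 10 4-methoxybenzyl alcohol
Product: 11 (E)-6-deoxy-3,4-O-isopropylidene-7-O-(4-methoxybenzyl)-2-O-(methoxymethyl)-D-galacto-hept-6-enono-1,5-lactone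
Conditions: Cu(OAc)2, Et3N, 4 Å MS, CH2Cl2, air, rt
Reagents that add atoms: none
Why: Chan–Lam-type oxidative C–O coupling of an alkenyl pinacol boronate with an aliphatic alcohol promoted by divalent copper. Transmetalation and reductive elimination proceed with retention, so the (E)-boronate should give the (E)-enol ether. Et3N buffers the medium against acetalisation of the product.

Step 10
Reactants: 11 (E)-6-deoxy-3,4-O-isopropylidene-7-O-(4-methoxybenzyl)-2-O-(methoxymethyl)-D-galacto-hept-6-enono-1,5-lactone
Product: 14 5,6-(isopropylidenedioxy)-2-(4-methoxybenzyloxy)-1-(methoxymethoxy)cyclohex-3-ene-1-carboxylic acid (target numbering; C1–OMOM cis to C5–O/C6–O; C2–OPMB cis to CO2H), via trimethylsilyl ketene acetal 12 (not isolated), via trimethylsilyl ester 13 (not isolated)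
Conditions: Me3SiCl/Et3N, KN(SiMe3)2, THF, −78 °C → rt; PhMe, 90 °C; aq. citric acid
Reagents that add atoms: none
Why: KN(SiMe3)2 deprotonates gal-C2 at −78 °C with Me3SiCl already present, so the enolate is trapped at once as cyclic ketene acetal 12 before the acetonide oxygen at gal-C3 can leave by E1cB. On warming, 12 should undergo a concerted suprafacial [3,3] shift (Ireland–Claisen rearrangement) in which gal-C2 bonds to the enol ether terminus gal-C7 (C1–C2), the ring O–gal-C5 bond breaks (O–C4) and C3=C4 appears; hydrolysis of silyl ester 13 then gives 14. The closest known reactions are the ring contraction of 6-alkenyl δ-lactone silyl ketene acetals to cyclohex-3-enecarboxylic acids and the Ireland–Claisen rearrangement of glycal esters, where the new bond is also made at an oxygen-bearing alkene carbon. The cyclohexene closes by transannular C–C bond formation inside a bicyclo[2.2.2]octane-like array: the lactone forces the six reacting atoms into a boat with gal-C2 and gal-C5 at bow and stern, a shape the cis-fused acetonide already favours. C1 is controlled by gal-C5, because the vinyl arm can reach the ketene acetal only from the face it occupies; this puts C1–OMOM cis to the C5 and C6 oxygens and the carboxyl group trans. C2 is controlled by the alkene geometry, because in the enforced boat the (E)-enol ether holds its OPMB on the outer side, eclipsed with OMOM in the transition state and therefore cis to the carboxyl group in the product. The step needs silylation to be faster than β-elimination, which the internal quench provides, and a shift fast enough for 12 to survive, which the donor oxygen at the migrating terminus and the silyloxy group both promote.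

Step 11
Reactants: 14 5,6-(isopropylidenedioxy)-2-(4-methoxybenzyloxy)-1-(methoxymethoxy)cyclohex-3-ene-1-carboxylic acid
Product: 15 [5,6-(isopropylidenedioxy)-2-(4-methoxybenzyloxy)-1-(methoxymethoxy)cyclohex-3-en-1-yl]methanol (configuration as in 14)
Conditions: LiAlH4, THF, 0 → 40 °C
Reagents that add atoms: none
Why: Hydride reduction of the carboxylic acid to the primary alcohol C7–OH. Ethers, acetals and the isolated alkene are inert to LiAlH4.

Step 12
Reactants: 15 [5,6-(isopropylidenedioxy)-2-(4-methoxybenzyloxy)-1-(methoxymethoxy)cyclohex-3-en-1-yl]methanol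
Product: 16 1-(hydroxymethyl)-5,6-(isopropylidenedioxy)-1-(methoxymethoxy)cyclohex-3-en-2-ol (target numbering; the C7/C2 diol; configuration as in 14)
Conditions: DDQ, CH2Cl2/pH 7 buffer, 0 °C
Reagents that add atoms: none
Why: Oxidative cleavage of the PMB ether by hydride abstraction and hydrolysis of the resulting oxocarbenium ion. The buffered aqueous phase spares the MOM ether and acetonide and favours hydrolysis over internal capture.

Step 13
Reactants: 16 1-(hydroxymethyl)-5,6-(isopropylidenedioxy)-1-(methoxymethoxy)cyclohex-3-en-2-ol; 17 benzoyl chloride
Product: 18 [2-(benzoyloxy)-5,6-(isopropylidenedioxy)-1-(methoxymethoxy)cyclohex-3-en-1-yl]methyl benzoate (configuration as in 14)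
Conditions: BzCl (2.5 equiv), pyridine, DMAP (cat.), CH2Cl2, 0 °C → rt
Reagents that add atoms: benzoyl chloride (the second equivalent beside reactant 17), O=C(Cl)c1ccccc1
Why: DMAP-catalysed acylation (nucleophilic catalysis) of the primary C7 and the hindered allylic C2 hydroxyls, which takes up two equivalents of benzoyl chloride; no other hydroxyl is free and no stereocentre is touched.

Step 14
Reactants: 18 [2-(benzoyloxy)-5,6-(isopropylidenedioxy)-1-(methoxymethoxy)cyclohex-3-en-1-yl]methyl benzoate
Product: 19 [2-(benzoyloxy)-1,5,6-trihydroxycyclohex-3-en-1-yl]methyl benzoate (1-OH/5-OH/6-OH cis; 2-OBz trans; absolute configuration as in 20)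
Conditions: TFA/H2O 9:1, 0 °C → rt
Reagents that add atoms: none
Why: Acid hydrolysis removes the isopropylidene acetal and the MOM ether together. Benzoates are stable to aqueous acid, and acyl migration is slow without base.

Step 15
Reactants: 19 [2-(benzoyloxy)-1,5,6-trihydroxycyclohex-3-en-1-yl]methyl benzoate; 17 benzoyl chloride
Product: 20 [(1S,2S,5S,6S)-2,5-bis(benzoyloxy)-1,6-dihydroxycyclohex-3-en-1-yl]methyl benzoate
Conditions: BzCl (1.05 equiv), pyridine, CH2Cl2, −40 → −20 °C
Reagents that add atoms: none
Why: Kinetic monoacylation. The allylic C5 hydroxyl is the least hindered, whereas C6–OH is shielded by the fully substituted C1 and the C1 hydroxyl is tertiary. Low temperature and the absence of DMAP should suppress benzoyl migration.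

## Compound list

1 | phenyl 1-thio-β-D-galactopyranoside | OC[C@H]1O[C@@H](Sc2ccccc2)[C@H](O)[C@@H](O)[C@H]1O | starting material
2 | phenyl 3,4-O-isopropylidene-1-thio-β-D-galactopyranoside | OC[C@H]1O[C@@H](Sc2ccccc2)[C@H](O)[C@H]3OC(C)(C)O[C@@H]13 | intermediate
3 | phenyl 6-O-(tert-butyldimethylsilyl)-3,4-O-isopropylidene-1-thio-β-D-galactopyranoside | CC(C)(C)[Si](C)(C)OC[C@H]1O[C@@H](Sc2ccccc2)[C@H](O)[C@H]3OC(C)(C)O[C@@H]13 | intermediate
4 | phenyl 6-O-(tert-butyldimethylsilyl)-3,4-O-isopropylidene-2-O-(methoxymethyl)-1-thio-β-D-galactopyranoside | CC(C)(C)[Si](C)(C)OC[C@H]1O[C@@H](Sc2ccccc2)[C@H](OCOC)[C@H]3OC(C)(C)O[C@@H]13 | intermediate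
5 | 6-O-(tert-butyldimethylsilyl)-3,4-O-isopropylidene-2-O-(methoxymethyl)-D-galactopyranose (anomeric mixture) | CC(C)(C)[Si](C)(C)OC[C@H]1OC(O)[C@H](OCOC)[C@H]3OC(C)(C)O[C@@H]13 | intermediate
6 | 6-O-(tert-butyldimethylsilyl)-3,4-O-isopropylidene-2-O-(methoxymethyl)-D-galactono-1,5-lactone | CC(C)(C)[Si](C)(C)OC[C@H]1OC(=O)[C@H](OCOC)[C@H]3OC(C)(C)O[C@@H]13 | intermediate
7 | 3,4-O-isopropylidene-2-O-(methoxymethyl)-D-galactono-1,5-lactone | OC[C@H]1OC(=O)[C@H](OCOC)[C@H]3OC(C)(C)O[C@@H]13 | intermediate
8 | 3,4-O-isopropylidene-2-O-(methoxymethyl)-D-galacto-hexodialdono-1,5-lactone (gal-C6 aldehyde of 7) | O=C[C@H]1OC(=O)[C@H](OCOC)[C@H]3OC(C)(C)O[C@@H]13 | intermediate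
9 | (E)-6,7-dideoxy-3,4-O-isopropylidene-2-O-(methoxymethyl)-7-(4,4,5,5-tetramethyl-1,3,2-dioxaborolan-2-yl)-D-galacto-hept-6-enono-1,5-lactone | CC1(C)OB(/C=C/[C@H]2OC(=O)[C@H](OCOC)[C@H]3OC(C)(C)O[C@@H]23)OC1(C)C | intermediate
10 | 4-methoxybenzyl alcohol | COc1ccc(CO)cc1 | starting material
11 | (E)-6-deoxy-3,4-O-isopropylidene-7-O-(4-methoxybenzyl)-2-O-(methoxymethyl)-D-galacto-hept-6-enono-1,5-lactone | COc1ccc(CO/C=C/[C@H]2OC(=O)[C@H](OCOC)[C@H]3OC(C)(C)O[C@@H]23)cc1 | intermediate
12 | trimethylsilyl ketene acetal of 11, gal-C1(OSiMe3)=gal-C2(OMOM) (not isolated) | COc1ccc(CO/C=C/[C@H]2OC(O[Si](C)(C)C)=C(OCOC)[C@H]3OC(C)(C)O[C@@H]23)cc1 | intermediate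
13 | trimethylsilyl ester of acid 14 (not isolated) | C[Si](C)(C)OC(=O)[C@@]1(OCOC)[C@@H](OCc2ccc(OC)cc2)C=C[C@@H]2OC(C)(C)O[C@H]12 | intermediate
14 | 5,6-(isopropylidenedioxy)-2-(4-methoxybenzyloxy)-1-(methoxymethoxy)cyclohex-3-ene-1-carboxylic acid (target numbering; 1-O, 5-O, 6-O cis; 2-O trans to them and cis to CO2H; absolute configuration as in 20) | OC(=O)[C@@]1(OCOC)[C@@H](OCc2ccc(OC)cc2)C=C[C@@H]2OC(C)(C)O[C@H]12 | intermediate
15 | [5,6-(isopropylidenedioxy)-2-(4-methoxybenzyloxy)-1-(methoxymethoxy)cyclohex-3-en-1-yl]methanol (configuration as in 14) | OC[C@@]1(OCOC)[C@@H](OCc2ccc(OC)cc2)C=C[C@@H]2OC(C)(C)O[C@H]12 | intermediate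
16 | 1-(hydroxymethyl)-5,6-(isopropylidenedioxy)-1-(methoxymethoxy)cyclohex-3-en-2-ol (target numbering; the C7/C2 diol; configuration as in 14) | OC[C@@]1(OCOC)[C@@H](O)C=C[C@@H]2OC(C)(C)O[C@H]12 | intermediate
17 | benzoyl chloride | O=C(Cl)c1ccccc1 | starting material
18 | [2-(benzoyloxy)-5,6-(isopropylidenedioxy)-1-(methoxymethoxy)cyclohex-3-en-1-yl]methyl benzoate (configuration as in 14) | O=C(OC[C@@]1(OCOC)[C@@H](OC(=O)c2ccccc2)C=C[C@@H]2OC(C)(C)O[C@H]12)c1ccccc1 | intermediate
19 | [2-(benzoyloxy)-1,5,6-trihydroxycyclohex-3-en-1-yl]methyl benzoate (1-OH, 5-OH, 6-OH cis; 2-OBz trans; absolute configuration as in 20) | O=C(OC[C@@]1(O)[C@@H](OC(=O)c2ccccc2)C=C[C@H](O)[C@@H]1O)c1ccccc1 | intermediate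
20 | [(1S,2S,5S,6S)-2,5-bis(benzoyloxy)-1,6-dihydroxycyclohex-3-en-1-yl]methyl benzoate (CNP0128482.4) | O=C(OC[C@@]1(O)[C@@H](OC(=O)c2ccccc2)C=C[C@H](OC(=O)c2ccccc2)[C@@H]1O)c1ccccc1 | target

## Step count and least certain steps

Total: 15 steps from 1. Longest linear sequence: 15 steps (the route is fully linear; 10 and 17 are bought).

**Step 10 (key step).** The likely failures are E1cB opening of the acetonide from the potassium enolate before silylation is complete, or decomposition of the ketene acetal competing with a slow boat rearrangement. The fallback keeps the same bond change but uses no enolate: a neutral thermal Claisen rearrangement of the corresponding glycal, a known reaction of 2-vinyl-3,4-dihydro-2H-pyrans. It sets out from 11. iBu2AlH at −78 °C would give the lactol F1, and MsCl/Et3N would eliminate through the anomeric mesylate to the 2-O-MOM glycal F2 (gal-C1=gal-C2 enol ether). Heating F2 in o-dichlorobenzene at about 180–200 °C should give, through the same boat, the cyclohexene carbaldehyde F3. NaBH4 reduction of F3 rejoins the route at 15.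

**Step 9.** The excess alcohol with amine may open the electrophilic δ-lactone by alcoholysis, and protodeboronation may compete with a slow coupling. The fallback sets out from aldehyde 8, so it also covers a failure of step 8. A Wittig reaction with (4-methoxybenzyloxymethyl)triphenylphosphonium chloride and KN(SiMe3)2 at −78 °C would give 11 together with its (Z)-isomer F4. F4 would be removed by chromatography on amine-deactivated silica, and the route is rejoined at 11.

**Step 15.** Site selectivity between the C5 and C6 hydroxyls may be poor, or the benzoyl group may migrate between these cis oxygens. The fallback sets out from 19. Trimethyl orthobenzoate with CSA would give the cyclic 5,6-orthobenzoate F5. Mild hydrolysis in aqueous acetic acid opens such orthoesters to the ester on the axial oxygen, which in the half-chair with C7 equatorial is the C5 oxygen. This gives 20 directly.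

**Step 12.** The oxidised PMB group may be captured internally by the neighbouring C7 hydroxyl, giving a six-membered p-methoxybenzylidene acetal instead of cleavage. The fallback sets out from 15 and removes the free hydroxyl first. Benzoylation (BzCl, pyridine) would give the C7 monobenzoate F6, DDQ would then give the C2 alcohol F7, and a second benzoylation with DMAP rejoins the route at 18. This costs one extra step.

## Further compounds

F1 | step 10 | lactol of 11: (E)-6-deoxy-3,4-O-isopropylidene-7-O-(4-methoxybenzyl)-2-O-(methoxymethyl)-D-galacto-hept-6-enopyranose | COc1ccc(CO/C=C/[C@H]2OC(O)[C@H](OCOC)[C@H]3OC(C)(C)O[C@@H]23)cc1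
F2 | step 10 | 2-O-MOM glycal of F1: (E)-1,5-anhydro-6-deoxy-3,4-O-isopropylidene-7-O-(4-methoxybenzyl)-2-O-(methoxymethyl)-D-lyxo-hepta-1,6-dienitol | COc1ccc(CO/C=C/[C@H]2OC=C(OCOC)[C@H]3OC(C)(C)O[C@@H]23)cc1
F3 | step 10 | 5,6-(isopropylidenedioxy)-2-(4-methoxybenzyloxy)-1-(methoxymethoxy)cyclohex-3-ene-1-carbaldehyde (configuration as in 14) | O=C[C@@]1(OCOC)[C@@H](OCc2ccc(OC)cc2)C=C[C@@H]2OC(C)(C)O[C@H]12
F4 | step 9 | (Z)-isomer of 11 | COc1ccc(CO/C=C\[C@H]2OC(=O)[C@H](OCOC)[C@H]3OC(C)(C)O[C@@H]23)cc1
F5 | step 15 | 5,6-O-(α-methoxybenzylidene) orthoester of 19 (orthoester carbon unassigned) | O=C(OC[C@@]1(O)[C@@H](OC(=O)c2ccccc2)C=C[C@@H]2OC(OC)(c3ccccc3)O[C@H]12)c1ccccc1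
F6 | step 12 | [5,6-(isopropylidenedioxy)-2-(4-methoxybenzyloxy)-1-(methoxymethoxy)cyclohex-3-en-1-yl]methyl benzoate | O=C(OC[C@@]1(OCOC)[C@@H](OCc2ccc(OC)cc2)C=C[C@@H]2OC(C)(C)O[C@H]12)c1ccccc1
F7 | step 12 | [2-hydroxy-5,6-(isopropylidenedioxy)-1-(methoxymethoxy)cyclohex-3-en-1-yl]methyl benzoate | O=C(OC[C@@]1(OCOC)[C@@H](O)C=C[C@@H]2OC(C)(C)O[C@H]12)c1ccccc1
A1 | alternative 1 | furan | c1ccoc1
A2 | alternative 1 | 2-bromoacrolein | C=C(Br)C=O
A3 | alternative 1 | exo-formyl 2-bromo-7-oxabicyclo[2.2.1]hept-5-ene-2-carbaldehyde | O=C[C@]1(Br)[C@H]2C=C[C@H](O2)C1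
A4 | alternative 2 | L-ribose (open-chain form) | C([C@@H]([C@@H]([C@@H](C=O)O)O)O)O
A5 | alternative 2 | open-chain C2 aldehyde with (Z)-vinyl iodide at C3, C1,C6-acetonide and C5, C7 benzoates | O=C(OC[C@]1(C=O)OC(C)(C)O[C@H]1[C@@H](OC(=O)c2ccccc2)/C=C\I)c1ccccc1
A6 | alternative 2 | cyclohexenol with free C2–OH, C1,C6-acetonide and C5, C7 benzoates | O=C(OC[C@@]1(OC(C)(C)O2)[C@@H](O)C=C[C@H](OC(=O)c3ccccc3)[C@@H]12)c1ccccc1
A7 | alternative 3 | (1-hydroxy-4-oxocyclohexa-2,5-dien-1-yl)methyl benzoate | O=C(OCC1(O)C=CC(=O)C=C1)c1ccccc1
A8 | alternative 3 | cyclohexanecarbaldehyde | O=CC1CCCCC1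
A9 | alternative 3 | cis-fused dioxolane enone with C1 and C6 set | O=C(OC[C@@]1(O[C@H](C2CCCCC2)O3)C=CC(=O)C[C@@H]13)c1ccccc1
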